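The readings were computed with constants of no real substance; the scatter is artificial.

A pitfall with a long run is to carry the early ratio of D to E through to the end.

| setting | east | north-east | flask |
|---|---|---|---|
| L | 0.25 M | 0.38 M | 0.25 M |
| Z | 0.125 M | 0.125 M | 0.125 M |
| remark | the very flask that is asked about, followed so far | run made earlier |  |
| time |  |  | 50 min |

- east (time / min: D / %, E / %): 0.667: 2.9, 1.0; 2.00: 8.1, 2.2; 4.00: 13.7, 4.2; 5.00: 16.1, 4.0; 8.00: 20.1, 6.0; 10.0: 21.6, 7.0
- north-east (time / min: D / %, E / %): 4.00: 12.7, 3.5; 6.00: 16.0, 4.5; 12.0: 19.5, 5.7; 20.0: 21.9, 6.9; 30.0: 21.6, 6.9; 50.0: 21.3, 8.3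

(readings scatter by 0.3 percentage points)

- ratio of D to E at 10 s
- ratio of D to E at 3.0 min
- ratio of D to E at 50 min
- which of D and E there is more of at 50 min

- percentages count the L that a species holds: one G counts as two
- D is meant together with its G
- what was read earlier has a scatter of 0.3 percentage points, one standard deviation
- reactions considered so far: L + Z <-> D; L + Z <-> E; L + D <-> G
- in an amount of D, one G counts as one D

The reactions considered are L + Z <-> D, L + Z <-> E and L + D <-> G, with unknown constants.

*What is the early ratio?* Summing D and E over the east readings up to 5.00 min gives s = 3.58, the selectivity factor. The north-east run reads 3.63 at 4.00 min. I take s for 10 s and 3.0 min.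

*Does it last?* No. In the north-east run, from 20.0 min to 50.0 min, D reads 21.9% and then 21.3%, while E goes from 6.9% to 8.3%. The ratio reads 2.57 at 50.0 min.

*How large is that fall?* Taken from s to that north-east reading, in logarithms, it is 0.144 decades. The scatter of that E reading is worth 0.0157 decades, so the fall is larger than that scatter.

*What do you scale it by?* I scale it by the Z left, charge minus D and E: 0.0125 M in that run. This gives 11.5 /M, the drift coefficient: decades of D/E lost by 50 min per unit of Z left at that time, read from this one run.

*But Z at 50 min is unread in the east flask.* True, and this is the weak spot. The quotient of D plus E over Z times L in the north-east run, counting one L for each, is 33.6 /M. It ignores the second L held in G. Applied to the east charges, it leaves 0.0212 M of Z. The fall is then 0.244 decades, so my ratio at 50 min is 2.04, with D ahead.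

The forecast gives 3.6 (3.1 to 4.1), 3.5 (3.1 to 3.9) and 2.35 (1.8 to 2.9), with D ahead: “so this is the kinetic ratio of two parallel channels”. My late ratio is lower than its figure.

The flask gives 3.58, 3.52 and 1.87, with D ahead, 24.0% against 12.8%.

    L + Z ⇌ D (K = 2.50 /M, k = 0.430 /M/min)
    L + Z ⇌ E (K = 24.0 /M, k = 0.120 /M/min)
    L + D ⇌ G, settled at all times (K = 47.0 /M)

In this flask both forward steps ran side by side as Z fell to 59.3% of its charge at 5.00 min, and half of the turnover of L + Z into D up to 50 min was done by 3.23 min. From 25.0 min to 50.0 min, D went from 25.2% to 24.0% and E from 9.71% to 12.8%, and at 50.0 min this flask held 0.0330 M of Z, more than my 0.0212 M; the coefficient on this Z gives 0.380 decades, and the flask's ratio fell by 0.282 from 10 s to 50 min. A neighbour flask with 0.62 M of L kept 3.26% of its Z at 50 min; the coefficient gives a ratio of 3.21, and that flask stands at 3.14.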